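## Retrosynthetic overview

1. Target ⇐ hydrogenolysis of its octabenzyl ether; all five benzene rings (two A rings, ring B, the central ring) are bought.
2. Upper C3–OH/C4–H ⇐ hydroboration–oxidation of a 4-aryl-2H-chromene; lower cis-3,4-diol ⇐ osmylation of a 2-aryl-2H-chromene; both additions occur anti to the C2 aryl group.
3. Both pyran rings (upper ring C and lower ring C) ⇐ one chiral-acid double dehydrative ring closure of an acyclic bis(allylic alcohol): two C–O bonds, two rings, both C2 stereocentres.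
4. Bis(allylic alcohol) ⇐ 1,2-addition of the central-ring aryllithium to the upper 2'-hydroxychalcone, so the C4–aryl bond is made on an open chain before any heterocycle exists.
5. Both chalcones ⇐ Claisen–Schmidt condensations of one acetophenone with tribenzyloxybenzaldehyde and with its 2-bromo derivative.

Assumption: a single phosphoramide enantiomer is taken to give the (2S)-chromene at both sites; which one does so is checked once on the single-ring model 6.

## Route

Step 1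
Reactants: 1 1-[4-(benzyloxy)-2-hydroxyphenyl]ethan-1-one; 2 3,4,5-tris(benzyloxy)benzaldehyde
Product: 3 (E)-1-[4-(benzyloxy)-2-hydroxyphenyl]-3-[3,4,5-tris(benzyloxy)phenyl]prop-2-en-1-one
Conditions: KOH (50% aq.), EtOH/THF, rt, 36 h
Reagents that add atoms: none
Why: Claisen–Schmidt aldol condensation gives the thermodynamic E-enone, the standard entry to benzyl-protected 2'-hydroxychalcones; no stereocentre is formed.

Step 2
Reactants: 2 3,4,5-tris(benzyloxy)benzaldehyde
Product: 4 2-bromo-3,4,5-tris(benzyloxy)benzaldehyde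
Conditions: NBS (1.1 equiv), DMF, rt, dark
Reagents that add atoms: N-bromosuccinimide, O=C1CCC(=O)N1Br
Why: Electrophilic aromatic bromination can only occur at the two equivalent free positions of the trialkoxy ring (ortho and para to benzyloxy groups), so the bromine lands next to the aldehyde-bearing carbon and next to a benzyloxy group.

Step 3
Reactants: 1 1-[4-(benzyloxy)-2-hydroxyphenyl]ethan-1-one; 4 2-bromo-3,4,5-tris(benzyloxy)benzaldehyde
Product: 5 (E)-1-[4-(benzyloxy)-2-hydroxyphenyl]-3-[2-bromo-3,4,5-tris(benzyloxy)phenyl]prop-2-en-1-one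
Conditions: KOH (50% aq.), EtOH/THF, rt, 36 h
Reagents that add atoms: none
Why: A second Claisen–Schmidt condensation gives the E-chalcone; the aryl bromide and benzyl ethers are inert to aqueous base.

Step 4
Reactants: 5 (E)-1-[4-(benzyloxy)-2-hydroxyphenyl]-3-[2-bromo-3,4,5-tris(benzyloxy)phenyl]prop-2-en-1-one
Product: 6 (E)-1-[4-(benzyloxy)-2-hydroxyphenyl]-3-[2-bromo-3,4,5-tris(benzyloxy)phenyl]prop-2-en-1-ol (racemic)
Conditions: NaBH4, CeCl3·7H2O, MeOH/THF, −20 °C; pH 7 buffer work-up, Et3N-deactivated silica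
Reagents that add atoms: none
Why: Luche reduction gives clean 1,2-reduction of the enone without conjugate reduction; the carbinol is left racemic on purpose because it is ionised in step 6, and neutral work-up prevents premature ring closure.

Step 5
Reactants: 6 (E)-1-[4-(benzyloxy)-2-hydroxyphenyl]-3-[2-bromo-3,4,5-tris(benzyloxy)phenyl]prop-2-en-1-ol; 3 (E)-1-[4-(benzyloxy)-2-hydroxyphenyl]-3-[3,4,5-tris(benzyloxy)phenyl]prop-2-en-1-one
Product: 8 (E)-1-[4-(benzyloxy)-2-hydroxyphenyl]-1-{2,3,4-tris(benzyloxy)-6-[(E)-3-[4-(benzyloxy)-2-hydroxyphenyl]-3-hydroxyprop-1-en-1-yl]phenyl}-3-[3,4,5-tris(benzyloxy)phenyl]prop-2-en-1-ol (mixture of carbinol stereoisomers), via trilithiated aryllithium 7 (not isolated)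
Conditions: 6, n-BuLi (3.05 equiv), THF, −78 °C; then sodium phenoxide of 3 (3 + NaH), LaCl3·2LiCl, THF, −78 → −30 °C; aq. NH4Cl, used crude
Reagents that add atoms: none
Why: After both OH groups are masked as lithium salts, bromine–lithium exchange gives an aryllithium that adds 1,2 to the Lewis-acid-activated chalcone carbonyl (aryllithiums favour 1,2- over 1,4-addition to chalcones); the two new carbinol centres need no control because both are destroyed in step 6.

Step 6
Reactants: 8 (E)-1-[4-(benzyloxy)-2-hydroxyphenyl]-1-{2,3,4-tris(benzyloxy)-6-[(E)-3-[4-(benzyloxy)-2-hydroxyphenyl]-3-hydroxyprop-1-en-1-yl]phenyl}-3-[3,4,5-tris(benzyloxy)phenyl]prop-2-en-1-ol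
Product: 10 (2S)-7-(benzyloxy)-4-{2,3,4-tris(benzyloxy)-6-[(2S)-7-(benzyloxy)-2H-chromen-2-yl]phenyl}-2-[3,4,5-tris(benzyloxy)phenyl]-2H-chromene, via mono-chromene allylic alcohol 9 (not isolated)
Conditions: 3,3'-bis(2,4,6-triisopropylphenyl)-5,5',6,6',7,7',8,8'-octahydro-1,1'-bi-2-naphthol N-triflylphosphoramide (10 mol%, the antipode that gives 2S in both rings), 4 Å MS, toluene, −78 → −40 °C
Reagents that add atoms: none
Why: Proposed new method: the strong chiral acid ionises first the tertiary doubly benzylic carbinol and then the secondary one to o-quinone-methide/allyl-cation contact ion pairs, each of which closes by phenol O-attack at the aryl-bearing terminus (oxa-6π ring closure/intramolecular allylic substitution), so the chiral anion sets C2 of both new pyran rings in one operation and an error at either centre appears as a separable diastereomer rather than as the enantiomer; the closest known reaction is the chiral N-triflylphosphoramide-catalysed enantioselective dehydrative cyclisation of a single 2-(hydroxyallyl)phenol to a 2-aryl-2H-chromene.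

Step 7
Reactants: 10 (2S)-7-(benzyloxy)-4-{2,3,4-tris(benzyloxy)-6-[(2S)-7-(benzyloxy)-2H-chromen-2-yl]phenyl}-2-[3,4,5-tris(benzyloxy)phenyl]-2H-chromene
Product: 11 (2R,3S,4S)-7-(benzyloxy)-2-{3,4,5-tris(benzyloxy)-2-[(2S)-7-(benzyloxy)-2-[3,4,5-tris(benzyloxy)phenyl]-2H-chromen-4-yl]phenyl}-3,4-dihydro-2H-chromene-3,4-diol
Conditions: OsO4 (4 mol%), NMO (1.1 equiv), acetone/THF/H2O, 0 °C
Reagents that add atoms: osmium tetroxide, O=[Os](=O)(=O)=O (delivers both oxygens); N-methylmorpholine N-oxide, C[N+]1([O-])CCOCC1, and water, O (net sources of the two oxygens as the osmium is turned over)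
Why: Upjohn syn-dihydroxylation attacks the cis-disubstituted styrenic alkene of the lower chromene on the face anti to its C2 aryl group, which gives the 2,3-trans-3,4-cis diol, while the trisubstituted upper alkene, shielded on both faces by the orthogonal 2,6-disubstituted aryl group at C4, should react more slowly.

Step 8
Reactants: 11 (2R,3S,4S)-7-(benzyloxy)-2-{3,4,5-tris(benzyloxy)-2-[(2S)-7-(benzyloxy)-2-[3,4,5-tris(benzyloxy)phenyl]-2H-chromen-4-yl]phenyl}-3,4-dihydro-2H-chromene-3,4-diol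
Product: 13 (2R,3S,4S)-7-(benzyloxy)-2-{3,4,5-tris(benzyloxy)-2-[(2R,3S,4S)-7-(benzyloxy)-3-hydroxy-2-[3,4,5-tris(benzyloxy)phenyl]-3,4-dihydro-2H-chromen-4-yl]phenyl}-3,4-dihydro-2H-chromene-3,4-diol, via C3-alkylborane 12 (not isolated)
Conditions: BH3·SMe2 (6 equiv), THF, 0 °C → rt; then NaOH, H2O2, 0 °C
Reagents that add atoms: hydrogen peroxide, OO (oxygen of the new C3 hydroxyl)
Why: Brown hydroboration–oxidation places boron on the less substituted C3 anti to the C2 aryl group and hydrogen on C4 from the same face, and oxidation with retention then gives the 2,3-trans-3,4-trans 4-arylflavan-3-ol (the known outcome for 4-arylflav-3-enes), the lower diol being held as a borate until work-up.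

Step 9
Reactants: 13 (2R,3S,4S)-7-(benzyloxy)-2-{3,4,5-tris(benzyloxy)-2-[(2R,3S,4S)-7-(benzyloxy)-3-hydroxy-2-[3,4,5-tris(benzyloxy)phenyl]-3,4-dihydro-2H-chromen-4-yl]phenyl}-3,4-dihydro-2H-chromene-3,4-diol
Product: 14 (2R,3S,4S)-2-{2-[(2R,3S,4S)-3,7-dihydroxy-2-(3,4,5-trihydroxyphenyl)-3,4-dihydro-2H-chromen-4-yl]-3,4,5-trihydroxyphenyl}-3,4-dihydro-2H-chromene-3,4,7-triol
Conditions: H2 (1 atm), Pd/C (10 wt% Pd), degassed THF/MeOH, rt, stopped at eight equivalents of uptake; Sephadex LH-20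
Reagents that add atoms: none
Why: Catalytic hydrogenolysis cleaves the eight aryl benzyl ethers far faster than the benzylic C4–OH or the ring C–O bonds under neutral acid-free conditions (as in the final debenzylation of p-hydroxyphenyl carbinols), and no stereocentre is touched.

## Compound list

1 | 1-[4-(benzyloxy)-2-hydroxyphenyl]ethan-1-one | CC(=O)c1ccc(OCc2ccccc2)cc1O | starting material
2 | 3,4,5-tris(benzyloxy)benzaldehyde | O=Cc1cc(OCc2ccccc2)c(OCc2ccccc2)c(OCc2ccccc2)c1 | starting material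
3 | (E)-1-[4-(benzyloxy)-2-hydroxyphenyl]-3-[3,4,5-tris(benzyloxy)phenyl]prop-2-en-1-one | O=C(/C=C/c1cc(OCc2ccccc2)c(OCc2ccccc2)c(OCc2ccccc2)c1)c1ccc(OCc2ccccc2)cc1O | intermediate
4 | 2-bromo-3,4,5-tris(benzyloxy)benzaldehyde | O=Cc1cc(OCc2ccccc2)c(OCc2ccccc2)c(OCc2ccccc2)c1Br | intermediate
5 | (E)-1-[4-(benzyloxy)-2-hydroxyphenyl]-3-[2-bromo-3,4,5-tris(benzyloxy)phenyl]prop-2-en-1-one | O=C(/C=C/c1cc(OCc2ccccc2)c(OCc2ccccc2)c(OCc2ccccc2)c1Br)c1ccc(OCc2ccccc2)cc1O | intermediate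
6 | (E)-1-[4-(benzyloxy)-2-hydroxyphenyl]-3-[2-bromo-3,4,5-tris(benzyloxy)phenyl]prop-2-en-1-ol (racemic) | OC(/C=C/c1cc(OCc2ccccc2)c(OCc2ccccc2)c(OCc2ccccc2)c1Br)c1ccc(OCc2ccccc2)cc1O | intermediate
7 | trilithio derivative of 6 (lithium alkoxide, lithium phenoxide, aryllithium in place of bromine) | [Li]OC(/C=C/c1cc(OCc2ccccc2)c(OCc2ccccc2)c(OCc2ccccc2)c1[Li])c1ccc(OCc2ccccc2)cc1O[Li] | intermediate (not isolated)
8 | (E)-1-[4-(benzyloxy)-2-hydroxyphenyl]-1-{2,3,4-tris(benzyloxy)-6-[(E)-3-[4-(benzyloxy)-2-hydroxyphenyl]-3-hydroxyprop-1-en-1-yl]phenyl}-3-[3,4,5-tris(benzyloxy)phenyl]prop-2-en-1-ol (mixture of carbinol stereoisomers) | OC(/C=C/c1cc(OCc2ccccc2)c(OCc2ccccc2)c(OCc2ccccc2)c1C(O)(/C=C/c1cc(OCc2ccccc2)c(OCc2ccccc2)c(OCc2ccccc2)c1)c1ccc(OCc2ccccc2)cc1O)c1ccc(OCc2ccccc2)cc1O | intermediate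
9 | (E)-1-[4-(benzyloxy)-2-hydroxyphenyl]-3-{3,4,5-tris(benzyloxy)-2-[(2S)-7-(benzyloxy)-2-[3,4,5-tris(benzyloxy)phenyl]-2H-chromen-4-yl]phenyl}prop-2-en-1-ol (carbinol epimers) | O(Cc9ccccc9)c1ccc2c(c1)O[C@H](c1cc(OCc9ccccc9)c(OCc9ccccc9)c(OCc9ccccc9)c1)C=C2c1c(/C=C/C(O)c2ccc(OCc9ccccc9)cc2O)cc(OCc9ccccc9)c(OCc9ccccc9)c1OCc9ccccc9 | intermediate (not isolated)
10 | (2S)-7-(benzyloxy)-4-{2,3,4-tris(benzyloxy)-6-[(2S)-7-(benzyloxy)-2H-chromen-2-yl]phenyl}-2-[3,4,5-tris(benzyloxy)phenyl]-2H-chromene | O(Cc9ccccc9)c1ccc2c(c1)O[C@H](c1cc(OCc9ccccc9)c(OCc9ccccc9)c(OCc9ccccc9)c1)C=C2c1c([C@H]2Oc3cc(OCc9ccccc9)ccc3C=C2)cc(OCc9ccccc9)c(OCc9ccccc9)c1OCc9ccccc9 | intermediate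
11 | (2R,3S,4S)-7-(benzyloxy)-2-{3,4,5-tris(benzyloxy)-2-[(2S)-7-(benzyloxy)-2-[3,4,5-tris(benzyloxy)phenyl]-2H-chromen-4-yl]phenyl}-3,4-dihydro-2H-chromene-3,4-diol | O(Cc9ccccc9)c1ccc2c(c1)O[C@H](c1cc(OCc9ccccc9)c(OCc9ccccc9)c(OCc9ccccc9)c1)C=C2c1c([C@H]2Oc3cc(OCc9ccccc9)ccc3[C@H](O)[C@@H]2O)cc(OCc9ccccc9)c(OCc9ccccc9)c1OCc9ccccc9 | intermediate
12 | C3-borane of 11: BH2 on C3 and H on C4 of the upper ring, both on the face opposite the C2 aryl group (same arrangement as 13 with BH2 in place of the C3 hydroxyl); lower cis-diol held as a cyclic hydridoborate | O(Cc9ccccc9)c1ccc2c(c1)O[C@H](c1cc(OCc9ccccc9)c(OCc9ccccc9)c(OCc9ccccc9)c1)[C@@H](B)[C@@H]2c1c([C@H]2Oc3cc(OCc9ccccc9)ccc3[C@H](OB4)[C@@H]2O4)cc(OCc9ccccc9)c(OCc9ccccc9)c1OCc9ccccc9 | intermediate (not isolated)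
13 | (2R,3S,4S)-7-(benzyloxy)-2-{3,4,5-tris(benzyloxy)-2-[(2R,3S,4S)-7-(benzyloxy)-3-hydroxy-2-[3,4,5-tris(benzyloxy)phenyl]-3,4-dihydro-2H-chromen-4-yl]phenyl}-3,4-dihydro-2H-chromene-3,4-diol | O(Cc9ccccc9)c1ccc2c(c1)O[C@H](c1cc(OCc9ccccc9)c(OCc9ccccc9)c(OCc9ccccc9)c1)[C@@H](O)[C@@H]2c1c([C@H]2Oc3cc(OCc9ccccc9)ccc3[C@H](O)[C@@H]2O)cc(OCc9ccccc9)c(OCc9ccccc9)c1OCc9ccccc9 | intermediate
14 | (2R,3S,4S)-2-{2-[(2R,3S,4S)-3,7-dihydroxy-2-(3,4,5-trihydroxyphenyl)-3,4-dihydro-2H-chromen-4-yl]-3,4,5-trihydroxyphenyl}-3,4-dihydro-2H-chromene-3,4,7-triol | Oc1ccc2c(c1)O[C@H](c1cc(O)c(O)c(O)c1)[C@@H](O)[C@@H]2c1c([C@H]2Oc3cc(O)ccc3[C@H](O)[C@@H]2O)cc(O)c(O)c1O | target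

## Step count and risks

Total step count: 9. Longest linear sequence: 8 steps (2 → 4 → 5 → 6 → 8 → 10 → 11 → 13 → 14); step 1 is the only side branch.

The three steps most likely to fail:

**Step 5.** A trilithiated, doubly ortho-substituted aryllithium must add to a phenoxide-deactivated enone, and the product 8 is very acid-labile. Fallback: mask the acidic groups covalently so that a mono-anionic aryllithium meets a neutral enone. It sets out from 6 (with 3). Silylation of 6 (TBSOTf, 2,6-lutidine, CH2Cl2, −40 °C) gives the bis(tert-butyldimethylsilyl) ether of 6 F1. The same treatment of 3 gives the 2'-O-tert-butyldimethylsilyl chalcone F2. F1 with n-BuLi (1.05 equiv, THF, −78 °C) followed by F2 gives the tris-silylated tertiary carbinol F3. Bu4NF/AcOH (THF, 0 °C) removes the three silyl groups without acid, and the fallback comes back to the route at 8.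

**Step 6.** One catalyst must control two different cyclisations: the 4-aryl case has close precedent, the 4-unsubstituted lower ring does not. Uncatalysed background closure and a 5-endo cation–alkene closure to an indene are possible leaks. Fallback: close the rings one at a time and rely on diastereomer separation anchored on the precedented centre. It sets out from 8. The weaker acid 3,3'-bis(2,4,6-triisopropylphenyl)-1,1'-binaphthyl-2,2'-diyl hydrogen phosphate (the enantiomer that gives 2S; toluene, −20 °C) ionises only the tertiary carbinol, and 9 is isolated. The lower ring is then closed without asymmetric control (pyridinium p-toluenesulfonate, CH2Cl2, 0 °C). This gives 10 together with its C2''-epimer, the (2S,2''R)-bis-chromene F4. Because the upper centre is fixed these are diastereomers, separated by chromatography here or as the diols after step 7, and the fallback comes back to the route at 10.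

**Step 7.** Osmylation has to select the lower cis-disubstituted alkene over the upper trisubstituted one. In addition, 10 and 11 may show slow rotation about the C4–aryl bond; the rotamers converge once C4 becomes sp3 in step 8. Fallback: install the diol before the second alkene exists. It sets out from 6. The same phosphoramide closes the single ring (toluene, −78 °C) to the (2S)-bromochromene F5. OsO4/NMO then gives the bromodiol F6 with only one alkene present. F6 with n-BuLi (3.05 equiv, THF, −78 °C; two equivalents for the diol, one for the exchange) and then the sodium phenoxide of 3 with LaCl3·2LiCl gives the tertiary carbinol F7. The 2S-selective phosphoramide enantiomer closes the upper ring of F7, and the fallback comes back to the route at 11.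

## Further compounds

F1 | step 5 | (E)-1-[4-(benzyloxy)-2-(tert-butyldimethylsilyloxy)phenyl]-3-[2-bromo-3,4,5-tris(benzyloxy)phenyl]prop-2-en-1-yl tert-butyldimethylsilyl ether (racemic) | CC(C)(C)[Si](C)(C)OC(/C=C/c1cc(OCc2ccccc2)c(OCc2ccccc2)c(OCc2ccccc2)c1Br)c1ccc(OCc2ccccc2)cc1O[Si](C)(C)C(C)(C)C
F2 | step 5 | (E)-1-[4-(benzyloxy)-2-(tert-butyldimethylsilyloxy)phenyl]-3-[3,4,5-tris(benzyloxy)phenyl]prop-2-en-1-one | O=C(/C=C/c1cc(OCc2ccccc2)c(OCc2ccccc2)c(OCc2ccccc2)c1)c1ccc(OCc2ccccc2)cc1O[Si](C)(C)C(C)(C)C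
F3 | step 5 | tris(tert-butyldimethylsilyl) ether of 8 (both phenols and the secondary carbinol silylated, tertiary carbinol free; stereoisomer mixture) | CC(C)(C)[Si](C)(C)OC(/C=C/c1cc(OCc2ccccc2)c(OCc2ccccc2)c(OCc2ccccc2)c1C(O)(/C=C/c1cc(OCc2ccccc2)c(OCc2ccccc2)c(OCc2ccccc2)c1)c1ccc(OCc2ccccc2)cc1O[Si](C)(C)C(C)(C)C)c1ccc(OCc2ccccc2)cc1O[Si](C)(C)C(C)(C)C
F4 | step 6 | (2S)-7-(benzyloxy)-4-{2,3,4-tris(benzyloxy)-6-[(2R)-7-(benzyloxy)-2H-chromen-2-yl]phenyl}-2-[3,4,5-tris(benzyloxy)phenyl]-2H-chromene | O(Cc9ccccc9)c1ccc2c(c1)O[C@H](c1cc(OCc9ccccc9)c(OCc9ccccc9)c(OCc9ccccc9)c1)C=C2c1c([C@@H]2Oc3cc(OCc9ccccc9)ccc3C=C2)cc(OCc9ccccc9)c(OCc9ccccc9)c1OCc9ccccc9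
F5 | step 7 | (2S)-7-(benzyloxy)-2-[2-bromo-3,4,5-tris(benzyloxy)phenyl]-2H-chromene | Brc1c([C@H]2Oc3cc(OCc9ccccc9)ccc3C=C2)cc(OCc9ccccc9)c(OCc9ccccc9)c1OCc9ccccc9
F6 | step 7 | (2R,3S,4S)-7-(benzyloxy)-2-[2-bromo-3,4,5-tris(benzyloxy)phenyl]-3,4-dihydro-2H-chromene-3,4-diol | Brc1c([C@H]2Oc3cc(OCc9ccccc9)ccc3[C@H](O)[C@@H]2O)cc(OCc9ccccc9)c(OCc9ccccc9)c1OCc9ccccc9
F7 | step 7 | (2R,3S,4S)-7-(benzyloxy)-2-{3,4,5-tris(benzyloxy)-2-[(E)-1-[4-(benzyloxy)-2-hydroxyphenyl]-1-hydroxy-3-[3,4,5-tris(benzyloxy)phenyl]prop-2-en-1-yl]phenyl}-3,4-dihydro-2H-chromene-3,4-diol (carbinol epimers) | OC(/C=C/c1cc(OCc9ccccc9)c(OCc9ccccc9)c(OCc9ccccc9)c1)(c1ccc(OCc9ccccc9)cc1O)c1c([C@H]2Oc3cc(OCc9ccccc9)ccc3[C@H](O)[C@@H]2O)cc(OCc9ccccc9)c(OCc9ccccc9)c1OCc9ccccc9
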